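Count the reagent.

| flask | starting material | reagent | remark | time |
|---|---|---|---|---|
| gamma | 15 mM | 1.8 equiv | run made earlier |  |
| dusk | 10 mM | 1.80 equiv |  | 10 min |
| spring | 10 mM | 3.60 equiv |  | 10 min |

gamma run (percent of the starting material charged)

| time / s | tris adduct / % | starting material / % |
|---|---|---|
| 20.0 | 12.7 | 1.8 |
| 40.0 | 19.1 | 0.5 |
| 60.0 | 24.3 | 0.8 |
| 80.0 | 25.0 | 0.5 |
| 90.0 | 24.9 | 0 |
| 120 | 26.2 | 0.9 |

(scatter of a reading: 1 percentage point)

- in percentages every species weighs as the starting material in it: one side product counts as two
- the numbers in the tables scatter by 1 percentage point (one standard deviation)

* which of the two there is more of at the end, counted by the starting material in each, dusk (tris adduct / side product)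
* which of the two there is more of at the end, counted by the starting material in each, spring (tris adduct / side product)
* final tris adduct, as a percentage of the starting material charged, in dusk
* final tris adduct, as a percentage of the starting material charged, in spring

I assume from its name that a tris adduct holds 3 units of reagent. Spring's equivalents divided by 3 then give 120%, the reagent cover: the share of the starting material that the charged reagent can carry to tris adduct. Dusk and gamma both have a cover of 60.0%. The crossing stands at a cover of one. Dusk lies below it, so reagent is the limiting reagent there and the ceiling on dusk's tris adduct is 60.0%. Spring lies above it, so the ceiling on spring's tris adduct is the whole charge of starting material.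

From below, gamma's last 3 readings average 25.4%, which fills 42.3% of its cover. Dusk has gamma's cover, so I put it near 25.4%, with side product ahead, though that is a lean, since side product is not among gamma's readings. If spring's cover fills no better than gamma's, spring reaches 50.7%. This floor is my assumption, and it stands 0.70 percentage points above half, so I lean thinly to tris adduct in spring.

The forecast gives 26% (from 23% to 29%) with side product ahead in dusk, and 54% (from 45% to 63%) with tris adduct ahead in spring, holding that “selectivity depends on the reagent/intermediate ratio, not on absolute concentration”. Its spring figure lies inside my bracket, above the floor.

Dusk ends with 30.0% tris adduct and 48.5% side product; spring ends with 25.4% side product and 74.6% tris adduct, which is 21 points above the forecast's tris adduct.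

    starting material + reagent → mono adduct + by-product (k = 9.60 M⁻¹ s⁻¹)
    reagent + mono adduct → bis adduct + by-product (k = 13.3 M⁻¹ s⁻¹)
    reagent + bis adduct → tris adduct + by-product (k = 3.96 M⁻¹ s⁻¹)
    starting material + bis adduct → side product (k = 21.8 M⁻¹ s⁻¹)

At the end of spring the starting material stands at 0% while 30.8% of the reagent is still free, and its cover of 120% has filled to 62.2%. The neighbour of spring with 1.40 equiv of reagent has a cover of 46.7%, below the crossing, and it ends with 0% of its reagent free and 10.8% tris adduct.

(The earlier runs and the new flask were computed with constants of no real substance.)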